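## Structural features

The target is a labdane diterpenoid (labdane numbering throughout: ring A = C1–C5, C10; ring B = C5–C10). It is a trans-fused decalin with a tetrasubstituted C8=C9 alkene that carries C17 on C8 and the (E)-3-methylpent-2-enoic acid chain (C11–C16) on C9. Five stereocentres form one block, C3–C4–C5–C6 with C10 on C5, configured (3R,4S,5R,6R,10S); C4 and C10 are quaternary and flank the C5 methine. On the β face the C20 methyl (on C10), the C19 acyloxymethyl (on C4) and the C6 hydroxyl are all axial and 1,3-syn to each other; the C3 isovalerate is axial on the α face, trans to C19. Three oxygens must be told apart: O3 and O19 carry isovalerates, O6 stays free. Fragile points are the two esters (no hydrolytic unmasking of the C15 acid is possible), possible O19→O6 acyl transfer, and the C8=C9 bond, which can move into conjugation whenever C6 is a ketone. The real difficulty is the congested C4(quaternary)–C5–C10(quaternary) bond set with the correct relative configuration at C4, C5, C6 and C10. The key step exploits two features: ring B is a cyclohexene (C5–C6–C7–C8=C9–C10, a Diels–Alder retron with C5=C6 as dienophile), and the C19 oxygen and the C6 substituent are syn-axial, so they can be tied by a one-atom bridge (C19–O–SO2–C6) that is not in the target.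

## Logic of the disconnections

27 ⇒ 25 (through 26) ⇒ 24. No skeletal bond is cut; the C15 carboxyl is taken back to a silyl-protected allylic alcohol. A free acid or ester at C15 would not survive the organolithium step 14, and ester hydrolysis at the end is excluded by the isovalerates. The gain is an inert side chain; the demand is an oxidation that spares the hindered 6-OH, the esters and the C8=C9 alkene.

24 ⇒ 23. The two acyl C–O bonds at O3 and O19 are cut. Both isovalerates can go on in one operation if O6 is differentiated by its syn-axial environment, so no protecting group is needed on the triol. The demand is that acylation stops after two esters.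

23 ⇒ 22 ⇒ 20. The C6–O bond is traced to a C6 ketone and this to the C6–S bond of a sultone; the C6–S and S–O19 bonds of 20 are not in the target. Sulfur serves as activating group for the key step and as a latent carbonyl. Its removal frees O19 and sets up the C6 carbinol. The demands are an α-metalation/oxygenation that does not move the C8=C9 bond and hydride delivery to the α face of C6.

20 ⇒ 19. The C3–H bond is cut (carbinol from ketone). The enantioselective step 8 gives the C3 epimer that the target does not have, and a trigonal C3 removes an axial substituent from the cycloaddition. The demand is equatorial hydride attack.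

19 ⇒ 18 (key). The C5–C10 and C6–C7 bonds are cut. In one sentence: an intramolecular Diels–Alder reaction of acyclic triene 18, whose dienophile is locked in a temporary sultone ring, closes both carbocycles at once. The gain is a bicycle with four stereocentres and a tetrasubstituted alkene reduced to a chain with one stereocentre (C4). The demands are a C9=C10 geometry with the tether trans to C8 and a dienophile reactive enough near 110 °C.

18 ⇒ 17 ⇒ 16 ⇒ 15. The C5=C6 bond (ring-closing metathesis) and the S–O19 ester bond are cut, and C3 returns to the carbinol level. This leaves a 1,3-diol with a vinyl group on the quaternary carbon. The demands are sulfonylation at the primary hydroxyl only and metathesis between the two monosubstituted alkenes only.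

15 ⇒ 13 + 14. The C3–C4 bond is cut. The quaternary stereocentre C4 with methyl, hydroxymethyl and vinyl is made in one catalytic enantioselective step from an achiral primary alcohol; all chirality of the route originates here. The demands are ligand-controlled facial selectivity and tolerance of the hindered diene.

13 ⇒ 12 ⇒ 6 + 10. The C12–C13 sp3–sp2 bond is cut. The side chain arrives with its E geometry preformed. The demand is retention of the alkenyl iodide geometry.

6 ⇒ 5 ⇒ 3. The C10–C20 and C8–C9 bonds are cut, both across a C9≡C10 alkyne. Syn addition across an alkyne is the most reliable way to a stereodefined tetrasubstituted alkene, and the directing C12 hydroxyl later becomes the handle for the side chain. The demands are methyl delivery to the distal carbon, syn addition and stereoretentive coupling.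

3 ⇒ 1 + 2. The C1–C10 bond is cut (acetylide alkylation), leading to two commercial pieces.

10 ⇒ 8 ⇒ 7. The C13–I and C14–H bonds are cut across an alkyne (hydrometalation), leading to a commercial alkynol.

## Other disconnections considered

Alternative 1: Cut C4–C5 and C9–C10 by cationic epoxy-polyene bicyclisation of A1 to A2; this is the first idea for a labdane. Anti opening of the epoxide would place the C3 oxygen equatorial (3β), the wrong epimer. The acetoxymethyl group on the epoxide carbon destabilises the initiating cation. Proton loss from the C8 cation would give regioisomeric alkenes. Above all, A2 has no oxygen at C6, so a late C–H oxidation or extra unsaturation would be needed. The chosen plan places the C6 heteroatom and the C8=C9 bond in the ring-forming event itself.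

Alternative 2: Build the decalin by Robinson annulation, starting from A3, then decorate stepwise: reductive alkylations at C4, and a C9–C11 sp2–sp3 coupling on enol triflate A4. Every stereocentre is then set one at a time by substrate control. A4 still lacks the C6 oxygen, which would require a separate enone or enol sequence on ring B. The redox and protecting-group count would clearly exceed that of the chosen route.

Alternative 3: Preform ring A and close ring B by Diels–Alder reaction of diene A5 with an alkynoate (cut C9–C10 and C7–C8) to give 1,4-diene A6. The quaternary C10 would have to form at a tetrasubstituted diene terminus, and the only facial bias would be the small difference between C18 and C19 on C4. A6 then needs anti-Markovnikov hydration of C5=C6 with subsequent correction at C6, and a three-carbon homologation of the C11 ester. The chosen plan controls the face through a ring constraint and carries the side chain from the start.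

Key step: step 12

Assumption: the iridium-catalysed tert-(hydroxy)prenylation (step 8) is taken to give the anti diol (secondary OH anti to CH2OH in the extended chain) with ligand-controlled absolute sense. The Tol-BINAP enantiomer is chosen to give the (S)-quaternary carbon drawn in 15; the carbinol configuration of 15 is erased in step 11. Compounds 1, 2, 7 and 14 are taken as commercial.

## Steps

Step 1
Reactants: 1 but-3-yn-1-ol; 2 tert-butyl(3-iodopropoxy)dimethylsilane
Product: 3 7-[(tert-butyldimethylsilyl)oxy]hept-3-yn-1-ol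
Conditions: n-BuLi (2.1 equiv), THF, −78 → −20 °C; then 2, DMPU, −20 °C → rt
Reagents that add atoms: none
Why: Acetylide alkylation (SN2 on a primary iodide); in the alkoxide–acetylide dianion the carbon terminus is the more nucleophilic site, so C-alkylation should dominate.

Step 2
Reactants: 3 7-[(tert-butyldimethylsilyl)oxy]hept-3-yn-1-ol
Product: 5 (3E)-7-[(tert-butyldimethylsilyl)oxy]-4-methyl-3-(prop-1-en-2-yl)hept-3-en-1-ol, via alkenylmagnesium alkoxide 4 (not isolated)
Conditions: MeMgBr (5 equiv), Fe(acac)3 (15 mol%), THF, −20 → 0 °C; then 2-bromopropene (6 equiv), Pd(PPh3)4 (5 mol%), rt → 50 °C; aq. NH4Cl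
Reagents that add atoms: methylmagnesium bromide C[Mg]Br; 2-bromopropene CC(Br)=C
Why: Alkoxide-directed iron-catalysed syn-carbomagnesiation should place methyl on the distal and magnesium on the proximal alkyne carbon (five-membered chelate). Kumada–Corriu coupling with retention then puts isopropenyl cis to the new methyl, which fixes the tetrasubstituted alkene geometry needed for step 12.

Step 3
Reactants: 5 (3E)-7-[(tert-butyldimethylsilyl)oxy]-4-methyl-3-(prop-1-en-2-yl)hept-3-en-1-ol
Product: 6 tert-butyl{[(4E)-7-iodo-4-methyl-5-(prop-1-en-2-yl)hept-4-en-1-yl]oxy}dimethylsilane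
Conditions: I2, PPh3, imidazole, CH2Cl2, 0 °C
Reagents that add atoms: iodine II
Why: Appel iodination of the primary alcohol under neutral conditions; the diene and the silyl ether should be untouched.

Step 4
Reactants: 7 but-2-yn-1-ol
Product: 8 (but-2-yn-1-yloxy)(tert-butyl)diphenylsilane
Conditions: TBDPSCl, imidazole, DMF, rt
Reagents that add atoms: tert-butyl(chloro)diphenylsilane CC(C)(C)[Si](Cl)(c1ccccc1)c1ccccc1
Why: Standard silylation of a primary alcohol; TBDPS is chosen to survive the later removal of the TBS group.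

Step 5
Reactants: 8 (but-2-yn-1-yloxy)(tert-butyl)diphenylsilane
Product: 10 tert-butyl{[(2E)-3-iodobut-2-en-1-yl]oxy}diphenylsilane, via alkenylzirconocene chloride 9 (not isolated)
Conditions: Cp2Zr(H)Cl (1.8 equiv), THF, rt → 40 °C; then I2, 0 °C
Reagents that add atoms: iodine II
Why: Hydrozirconation–iodination: syn addition of Zr–H, zirconium settling on the less hindered methyl-bearing carbon under equilibrating conditions, and iodinolysis with retention should give the (E)-iodide.

Step 6
Reactants: 6 tert-butyl{[(4E)-7-iodo-4-methyl-5-(prop-1-en-2-yl)hept-4-en-1-yl]oxy}dimethylsilane; 10 tert-butyl{[(2E)-3-iodobut-2-en-1-yl]oxy}diphenylsilane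
Product: 12 (2E,6E)-10-[(tert-butyldimethylsilyl)oxy]-1-[(tert-butyldiphenylsilyl)oxy]-3,7-dimethyl-6-(prop-1-en-2-yl)deca-2,6-diene, via alkylzinc iodide 11 (not isolated)
Conditions: Zn dust (activated), LiCl, THF, 40 °C; then 10, Pd(PPh3)4 (5 mol%), THF, 50 °C
Reagents that add atoms: none
Why: Zinc insertion into the primary iodide followed by Negishi coupling, which proceeds with retention of the alkenyl iodide geometry and so sets the 13E alkene.

Step 7
Reactants: 12 (2E,6E)-10-[(tert-butyldimethylsilyl)oxy]-1-[(tert-butyldiphenylsilyl)oxy]-3,7-dimethyl-6-(prop-1-en-2-yl)deca-2,6-diene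
Product: 13 (4E,8E)-10-[(tert-butyldiphenylsilyl)oxy]-4,8-dimethyl-5-(prop-1-en-2-yl)deca-4,8-dien-1-ol
Conditions: PPTS (cat.), MeOH, rt
Reagents that add atoms: none
Why: Acid-catalysed methanolysis should remove the primary TBS ether much faster than the TBDPS ether; the conditions are mild enough for the diene.

Step 8
Reactants: 13 (4E,8E)-10-[(tert-butyldiphenylsilyl)oxy]-4,8-dimethyl-5-(prop-1-en-2-yl)deca-4,8-dien-1-ol; 14 2-methyl-2-vinyloxirane (racemic)
Product: 15 (2S,3S,6E,10E)-12-[(tert-butyldiphenylsilyl)oxy]-2-ethenyl-2,6,10-trimethyl-7-(prop-1-en-2-yl)dodeca-6,10-diene-1,3-diol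
Conditions: 14 (3 equiv), cyclometallated π-allyliridium C,O-benzoate complex of Tol-BINAP (5 mol%; ligand enantiomer per the assumption), K3PO4 (5 mol%), THF, 60 °C
Reagents that add atoms: none
Why: Iridium-catalysed transfer-hydrogenative carbonyl tert-(hydroxy)prenylation: the alcohol is dehydrogenated to the aldehyde, 14 gives a π-allyliridium, and addition through a closed chair transition state under ligand control should set the quaternary carbon (labdane C4) enantioselectively. Only this centre is carried on, and the hindered tri- and tetrasubstituted alkenes should be spectators.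

Step 9
Reactants: 15 (2S,3S,6E,10E)-12-[(tert-butyldiphenylsilyl)oxy]-2-ethenyl-2,6,10-trimethyl-7-(prop-1-en-2-yl)dodeca-6,10-diene-1,3-diol
Product: 16 (2S,3S,6E,10E)-12-[(tert-butyldiphenylsilyl)oxy]-2-ethenyl-3-hydroxy-2,6,10-trimethyl-7-(prop-1-en-2-yl)dodeca-6,10-dien-1-yl ethenesulfonate
Conditions: 2-chloroethanesulfonyl chloride (1.1 equiv), Et3N (2.5 equiv), CH2Cl2, −40 → 0 °C
Reagents that add atoms: 2-chloroethanesulfonyl chloride ClCCS(Cl)(=O)=O
Why: Sulfonylation with in situ elimination to the ethenesulfonate; the primary alcohol should react ahead of the secondary alcohol next to the quaternary carbon.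

Step 10
Reactants: 16 (2S,3S,6E,10E)-12-[(tert-butyldiphenylsilyl)oxy]-2-ethenyl-3-hydroxy-2,6,10-trimethyl-7-(prop-1-en-2-yl)dodeca-6,10-dien-1-yl ethenesulfonate
Product: 17 (5S)-5-[(1S,4E,8E)-10-{[tert-butyl(diphenyl)silyl]oxy}-1-hydroxy-4,8-dimethyl-5-(prop-1-en-2-yl)deca-4,8-dien-1-yl]-5-methyl-5,6-dihydro-1,2-oxathiine 2,2-dioxide
Conditions: Grubbs second-generation catalyst (5–10 mol%), CH2Cl2 (0.005 M), 40 °C
Reagents that add atoms: none
Why: Ring-closing metathesis to an α,β-unsaturated δ-sultone; six-ring closure between the two monosubstituted alkenes, helped by the quaternary centre (Thorpe–Ingold effect), should outpace any reaction at the 1,1-di-, tri- and tetrasubstituted alkenes.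

Step 11
Reactants: 17 (5S)-5-[(1S,4E,8E)-10-{[tert-butyl(diphenyl)silyl]oxy}-1-hydroxy-4,8-dimethyl-5-(prop-1-en-2-yl)deca-4,8-dien-1-yl]-5-methyl-5,6-dihydro-1,2-oxathiine 2,2-dioxide
Product: 18 (5S)-5-[(4E,8E)-10-{[tert-butyl(diphenyl)silyl]oxy}-4,8-dimethyl-5-(prop-1-en-2-yl)deca-4,8-dienoyl]-5-methyl-5,6-dihydro-1,2-oxathiine 2,2-dioxide
Conditions: Dess–Martin periodinane, NaHCO3, CH2Cl2, 0 °C → rt
Reagents that add atoms: none
Why: Dess–Martin oxidation of the only free alcohol; it makes C3 trigonal for the cycloaddition and prepares the correction of the C3 configuration.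

Step 12
Reactants: 18 (5S)-5-[(4E,8E)-10-{[tert-butyl(diphenyl)silyl]oxy}-4,8-dimethyl-5-(prop-1-en-2-yl)deca-4,8-dienoyl]-5-methyl-5,6-dihydro-1,2-oxathiine 2,2-dioxide
Product: 19 (4S,5R,6R,10S)-15-[(tert-butyldiphenylsilyl)oxy]-19-hydroxy-3-oxolabda-8,13E-diene-6β-sulfonic acid δ-sultone (trans-decalin with 5α-H and 10β-CH3; C19–O–SO2–C6 bridge on the β face)
Conditions: toluene (0.005 M), BHT (cat.), 110–130 °C, sealed tube
Reagents that add atoms: none
Why: Thermal type 1 intramolecular Diels–Alder reaction (1,7,9-decatriene class) with a sulfonyl-activated dienophile, closest to the known intramolecular cycloadditions of vinylsulfonates and alkenyl sulfones; the mechanism is a concerted, asynchronous [4+2]. Ring A closes as a six-membered ring through the C5–C10 bond with the C1–C4 tether in a chair; ring B closes as the cyclohexene through C5–C10 and C6–C7, and the C8=C9 alkene appears regiospecifically between the inner diene carbons. The sultone ring holds the C19–C4–C5=C6 torsion near 15–25°, so C19 must become axial, the tether carbon C3 lies anticlinal to C6 on one face of the dienophile and the C18 methyl on the other; the diene can reach C5 only from the C3 face, which translates the C4 configuration into that of C5. The same constraint rules out a chair-like cis-fused transition state, and with the tether in the outside position of the diene, C10 closes with its methyl anti to H5 (trans-decalin, 10β-CH3). C6 is set by suprafacial addition to the ring-locked (Z)-alkene, with sulfur ending β and cis to C19. The selectivities needed are trans fusion and dienophile face; both are secured by the temporary ring and by the diene geometry from step 2. The activated dienophile should allow reaction near 110 °C, below the range in which the 1,5-hydrogen shift of the cis-methyl diene becomes fast.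

Step 13
Reactants: 19 (4S,5R,6R,10S)-15-[(tert-butyldiphenylsilyl)oxy]-19-hydroxy-3-oxolabda-8,13E-diene-6β-sulfonic acid δ-sultone
Product: 20 (3R,4S,5R,6R,10S)-15-[(tert-butyldiphenylsilyl)oxy]-3α,19-dihydroxylabda-8,13E-diene-6β-sulfonic acid δ-sultone (3α-OH axial)
Conditions: L-Selectride, THF, −78 °C; aq. work-up
Reagents that add atoms: none
Why: Equatorial attack of the bulky trialkylborohydride on the C3 ketone next to the quaternary C4 should give the axial 3α-alcohol, as is usual for 4,4-disubstituted 3-oxo terpenoids.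

Step 14
Reactants: 20 (3R,4S,5R,6R,10S)-15-[(tert-butyldiphenylsilyl)oxy]-3α,19-dihydroxylabda-8,13E-diene-6β-sulfonic acid δ-sultone
Product: 22 (3R,4S,5R,10S)-15-[(tert-butyldiphenylsilyl)oxy]-3α,19-dihydroxylabda-8,13E-dien-6-one, via dilithiated sultone 21 (not isolated)
Conditions: n-BuLi (2.2 equiv), THF, −78 °C; then bis(trimethylsilyl) peroxide, −78 → −20 °C; pH 7 buffer
Reagents that add atoms: bis(trimethylsilyl) peroxide C[Si](C)(C)OO[Si](C)(C)C
Why: Oxidative desulfonylation: after alkoxide formation the sultone is lithiated at C6, and oxygen transfer from the silyl peroxide gives an α-silyloxy sulfonate that collapses to the C6 ketone with loss of sulfite, releasing the C19 alcohol. A low-temperature neutral quench should protonate any dienolate at C7 and keep the alkene at C8=C9.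

Step 15
Reactants: 22 (3R,4S,5R,10S)-15-[(tert-butyldiphenylsilyl)oxy]-3α,19-dihydroxylabda-8,13E-dien-6-one
Product: 23 (3R,4S,5R,6R,10S)-15-[(tert-butyldiphenylsilyl)oxy]labda-8,13E-diene-3α,6β,19-triol
Conditions: NaBH4, CeCl3·7H2O, MeOH, −40 °C
Reagents that add atoms: none
Why: Luche-type carbonyl reduction; the β face of C6 is shielded by the syn-axial C20 methyl and C19 hydroxymethyl, so hydride should arrive from the α face and give the axial 6β-alcohol.

Step 16
Reactants: 23 (3R,4S,5R,6R,10S)-15-[(tert-butyldiphenylsilyl)oxy]labda-8,13E-diene-3α,6β,19-triol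
Product: 24 15-[(tert-butyldiphenylsilyl)oxy]-6β-hydroxylabda-8,13E-diene-3α,19-diyl bis(3-methylbutanoate)
Conditions: 3-methylbutanoic anhydride (2.5 equiv), DMAP (0.3 equiv), Et3N, CH2Cl2, 0 °C → rt
Reagents that add atoms: 3-methylbutanoic anhydride CC(C)CC(=O)OC(=O)CC(C)C
Why: DMAP-catalysed acylation; the primary C19-OH and the 3α-OH should react, while the 6β-OH, syn-axial to both C19 and C20, should stay free (steric differentiation).

Step 17
Reactants: 24 15-[(tert-butyldiphenylsilyl)oxy]-6β-hydroxylabda-8,13E-diene-3α,19-diyl bis(3-methylbutanoate)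
Product: 25 6β,15-dihydroxylabda-8,13E-diene-3α,19-diyl bis(3-methylbutanoate)
Conditions: HF·pyridine, pyridine, THF, 0 °C → rt
Reagents that add atoms: none
Why: Fluoride cleavage of the silyl ether under buffered, non-hydrolytic conditions that should spare both esters and avoid acyl transfer.

Step 18
Reactants: 25 6β,15-dihydroxylabda-8,13E-diene-3α,19-diyl bis(3-methylbutanoate)
Product: 27 (3R,4S,5R,6R,10S)-6β-hydroxy-3α,19-bis(3-methylbutanoyloxy)labda-8,13E-dien-15-oic acid (target CNP0333611.1), via enal 26 (not isolated)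
Conditions: TEMPO (cat.), PhI(OAc)2, CH2Cl2, rt; then t-BuOH/H2O, 2-methylbut-2-ene, NaClO2, NaH2PO4, 0 °C → rt
Reagents that add atoms: sodium chlorite [Na+].[O-]Cl=O
Why: TEMPO/PhI(OAc)2 should oxidise the primary allylic alcohol to the enal without touching the hindered secondary alcohol; Pinnick oxidation with an alkene scavenger then gives the acid without affecting the alkenes or esters.

## Compound list

1 | but-3-yn-1-ol | C#CCCO | starting material
2 | tert-butyl(3-iodopropoxy)dimethylsilane | ICCCO[Si](C)(C)C(C)(C)C | starting material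
3 | 7-[(tert-butyldimethylsilyl)oxy]hept-3-yn-1-ol | OCCC#CCCCO[Si](C)(C)C(C)(C)C | intermediate
4 | bromomagnesium 3-(bromomagnesio)-7-[(tert-butyldimethylsilyl)oxy]-4-methylhept-3-en-1-olate (Mg cis to the new methyl) | Br[Mg]OCC/C([Mg]Br)=C(/C)CCCO[Si](C)(C)C(C)(C)C | intermediate (not isolated)
5 | (3E)-7-[(tert-butyldimethylsilyl)oxy]-4-methyl-3-(prop-1-en-2-yl)hept-3-en-1-ol | C=C(C)/C(CCO)=C(\C)CCCO[Si](C)(C)C(C)(C)C | intermediate
6 | tert-butyl{[(4E)-7-iodo-4-methyl-5-(prop-1-en-2-yl)hept-4-en-1-yl]oxy}dimethylsilane | C=C(C)/C(CCI)=C(\C)CCCO[Si](C)(C)C(C)(C)C | intermediate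
7 | but-2-yn-1-ol | CC#CCO | starting material
8 | (but-2-yn-1-yloxy)(tert-butyl)diphenylsilane | CC#CCO[Si](c1ccccc1)(c1ccccc1)C(C)(C)C | intermediate
9 | chlorobis(cyclopentadienyl)[(2E)-4-{[tert-butyl(diphenyl)silyl]oxy}but-2-en-2-yl]zirconium | C/C(=C\CO[Si](c1ccccc1)(c1ccccc1)C(C)(C)C)[Zr](Cl)(C1C=CC=C1)C1C=CC=C1 | intermediate (not isolated)
10 | tert-butyl{[(2E)-3-iodobut-2-en-1-yl]oxy}diphenylsilane | C/C(I)=C\CO[Si](c1ccccc1)(c1ccccc1)C(C)(C)C | intermediate
11 | {(3E)-7-[(tert-butyldimethylsilyl)oxy]-4-methyl-3-(prop-1-en-2-yl)hept-3-en-1-yl}zinc iodide | C=C(C)/C(CC[Zn]I)=C(\C)CCCO[Si](C)(C)C(C)(C)C | intermediate (not isolated)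
12 | (2E,6E)-10-[(tert-butyldimethylsilyl)oxy]-1-[(tert-butyldiphenylsilyl)oxy]-3,7-dimethyl-6-(prop-1-en-2-yl)deca-2,6-diene | C=C(C)/C(CC/C(C)=C/CO[Si](c1ccccc1)(c1ccccc1)C(C)(C)C)=C(\C)CCCO[Si](C)(C)C(C)(C)C | intermediate
13 | (4E,8E)-10-[(tert-butyldiphenylsilyl)oxy]-4,8-dimethyl-5-(prop-1-en-2-yl)deca-4,8-dien-1-ol | C=C(C)/C(CC/C(C)=C/CO[Si](c1ccccc1)(c1ccccc1)C(C)(C)C)=C(\C)CCCO | intermediate
14 | 2-methyl-2-vinyloxirane (isoprene monoxide, racemic) | CC1(C=C)CO1 | starting material
15 | (2S,3S,6E,10E)-12-[(tert-butyldiphenylsilyl)oxy]-2-ethenyl-2,6,10-trimethyl-7-(prop-1-en-2-yl)dodeca-6,10-diene-1,3-diol | C=C(C)/C(CC/C(C)=C/CO[Si](c1ccccc1)(c1ccccc1)C(C)(C)C)=C(\C)CC[C@H](O)[C@](C)(CO)C=C | intermediate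
16 | (2S,3S,6E,10E)-12-[(tert-butyldiphenylsilyl)oxy]-2-ethenyl-3-hydroxy-2,6,10-trimethyl-7-(prop-1-en-2-yl)dodeca-6,10-dien-1-yl ethenesulfonate | C=C(C)/C(CC/C(C)=C/CO[Si](c1ccccc1)(c1ccccc1)C(C)(C)C)=C(\C)CC[C@H](O)[C@](C)(COS(=O)(=O)C=C)C=C | intermediate
17 | (5S)-5-[(1S,4E,8E)-10-{[tert-butyl(diphenyl)silyl]oxy}-1-hydroxy-4,8-dimethyl-5-(prop-1-en-2-yl)deca-4,8-dien-1-yl]-5-methyl-5,6-dihydro-1,2-oxathiine 2,2-dioxide | C=C(C)/C(CC/C(C)=C/CO[Si](c1ccccc1)(c1ccccc1)C(C)(C)C)=C(\C)CC[C@H](O)[C@]1(C)COS(=O)(=O)C=C1 | intermediate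
18 | (5S)-5-[(4E,8E)-10-{[tert-butyl(diphenyl)silyl]oxy}-4,8-dimethyl-5-(prop-1-en-2-yl)deca-4,8-dienoyl]-5-methyl-5,6-dihydro-1,2-oxathiine 2,2-dioxide | C=C(C)/C(CC/C(C)=C/CO[Si](c1ccccc1)(c1ccccc1)C(C)(C)C)=C(\C)CCC(=O)[C@]1(C)COS(=O)(=O)C=C1 | intermediate
19 | (4S,5R,6R,10S)-15-[(tert-butyldiphenylsilyl)oxy]-19-hydroxy-3-oxolabda-8,13E-diene-6β-sulfonic acid δ-sultone | CC1=C(CC/C(C)=C/CO[Si](c5ccccc5)(c5ccccc5)C(C)(C)C)[C@@]2(C)CCC(=O)[C@](C)(CO3)[C@@H]2[C@H](S3(=O)=O)C1 | intermediate
20 | (3R,4S,5R,6R,10S)-15-[(tert-butyldiphenylsilyl)oxy]-3α,19-dihydroxylabda-8,13E-diene-6β-sulfonic acid δ-sultone | CC1=C(CC/C(C)=C/CO[Si](c5ccccc5)(c5ccccc5)C(C)(C)C)[C@@]2(C)CC[C@@H](O)[C@](C)(CO3)[C@@H]2[C@H](S3(=O)=O)C1 | intermediate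
21 | C6-lithiated lithium 3-alkoxide of 20 | CC1=C(CC/C(C)=C/CO[Si](c5ccccc5)(c5ccccc5)C(C)(C)C)[C@@]2(C)CC[C@@H](O[Li])[C@](C)(CO3)[C@@H]2C([Li])(S3(=O)=O)C1 | intermediate (not isolated)
22 | (3R,4S,5R,10S)-15-[(tert-butyldiphenylsilyl)oxy]-3α,19-dihydroxylabda-8,13E-dien-6-one | CC1=C(CC/C(C)=C/CO[Si](c5ccccc5)(c5ccccc5)C(C)(C)C)[C@@]2(C)CC[C@@H](O)[C@](C)(CO)[C@@H]2C(=O)C1 | intermediate
23 | (3R,4S,5R,6R,10S)-15-[(tert-butyldiphenylsilyl)oxy]labda-8,13E-diene-3α,6β,19-triol | CC1=C(CC/C(C)=C/CO[Si](c5ccccc5)(c5ccccc5)C(C)(C)C)[C@@]2(C)CC[C@@H](O)[C@](C)(CO)[C@@H]2[C@H](O)C1 | intermediate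
24 | 15-[(tert-butyldiphenylsilyl)oxy]-6β-hydroxylabda-8,13E-diene-3α,19-diyl bis(3-methylbutanoate) | CC1=C(CC/C(C)=C/CO[Si](c5ccccc5)(c5ccccc5)C(C)(C)C)[C@@]2(C)CC[C@@H](OC(=O)CC(C)C)[C@](C)(COC(=O)CC(C)C)[C@@H]2[C@H](O)C1 | intermediate
25 | 6β,15-dihydroxylabda-8,13E-diene-3α,19-diyl bis(3-methylbutanoate) | CC1=C(CC/C(C)=C/CO)[C@@]2(C)CC[C@@H](OC(=O)CC(C)C)[C@](C)(COC(=O)CC(C)C)[C@@H]2[C@H](O)C1 | intermediate
26 | 6β-hydroxy-15-oxolabda-8,13E-diene-3α,19-diyl bis(3-methylbutanoate) | CC1=C(CC/C(C)=C/C=O)[C@@]2(C)CC[C@@H](OC(=O)CC(C)C)[C@](C)(COC(=O)CC(C)C)[C@@H]2[C@H](O)C1 | intermediate (not isolated)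
27 | (3R,4S,5R,6R,10S)-6β-hydroxy-3α,19-bis(3-methylbutanoyloxy)labda-8,13E-dien-15-oic acid (CNP0333611.1) | CC1=C(CC/C(C)=C/C(=O)O)[C@@]2(C)CC[C@@H](OC(=O)CC(C)C)[C@](C)(COC(=O)CC(C)C)[C@@H]2[C@H](O)C1 | target

## Step count and risk

Total steps: 18. Longest linear sequence: 16 (steps 1–3 and 6–18); steps 4 and 5 form the side branch.

Least certain steps:

Step 12 (key step). The cycloaddition may be too slow at temperatures the diene tolerates, so that the 1,5-hydrogen shift of the cis-methyl diene and oligomerisation of the unsaturated sultone take over. Less likely, closure through a boat-like tether gives cis ring fusion. The fallback sets out from 15 and returns at 22; it gives up the temporary ring in favour of an acyclic, less hindered (E)-dienophile. Selective silylation of the primary hydroxyl of 15 (TBSCl, imidazole) would give the C19 tert-butyldimethylsilyl ether F1. Dess–Martin oxidation would give the C3 ketone F2, and cross-metathesis with phenyl vinyl sulfone (Hoveyda–Grubbs II) the (E)-alkenyl phenyl sulfone F3. Thermal intramolecular Diels–Alder reaction through the endo, chair-tether transition state would give the trans-fused 6α-phenylsulfonyl decalin F4. Here only the C4 stereocentre biases the dienophile face, so diastereomers may have to be separated. L-Selectride would then give the 3α-alcohol F5, and n-BuLi (2 equiv) followed by bis(trimethylsilyl) peroxide the C6 ketone F6; PPTS/MeOH removes the TBS group and returns 22.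

Step 14. Butyllithium may attack at sulfur (ring opening) instead of deprotonating at C6, and base may move the C8=C9 bond into conjugation once the C6 ketone has formed. The fallback runs from 20 to 23 and bypasses 22. Deprotonation with LDA (2.2 equiv) and trapping with 2-isopropoxy-4,4,5,5-tetramethyl-1,3,2-dioxaborolane would give the isolable α-boryl sultone F7. Oxidation of the C–B bond with buffered sodium perborate, with NaBH4/CeCl3 added to the same flask so that the ketone is reduced as it forms, would give 23.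

Step 2. Transmetalation of the chelated, tetrasubstituted alkenylmagnesium may be slow, so that protonation and consumption of the electrophile by excess methyl Grignard outrun the coupling. The fallback runs from 3 to 5: the same carbomagnesiation is quenched with iodine to give the alkenyl iodide F8, and Suzuki–Miyaura coupling with isopropenylboronic acid pinacol ester (PdCl2(dppf), K3PO4, THF/H2O) then gives 5.

Step 16. The three hydroxyls may not be differentiated cleanly: acylation may reach O6 or stall at the hindered O3. The fallback runs from 22 to 24 and acylates while C6 is still a ketone: 22 with 3-methylbutanoic anhydride/DMAP would give the keto diester F9, and NaBH4/CeCl3 at −40 °C then gives 24.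

## Further compounds

F1 | step 12 | (2S,3S,6E,10E)-1-[(tert-butyldimethylsilyl)oxy]-12-[(tert-butyldiphenylsilyl)oxy]-2-ethenyl-2,6,10-trimethyl-7-(prop-1-en-2-yl)dodeca-6,10-dien-3-ol (C19 TBS ether of 15) | C=C(C)/C(CC/C(C)=C/CO[Si](c1ccccc1)(c1ccccc1)C(C)(C)C)=C(\C)CC[C@H](O)[C@](C)(CO[Si](C)(C)C(C)(C)C)C=C
F2 | step 12 | C3 ketone of F1 (quaternary carbon configured as in 15) | C=C(C)/C(CC/C(C)=C/CO[Si](c1ccccc1)(c1ccccc1)C(C)(C)C)=C(\C)CCC(=O)[C@](C)(CO[Si](C)(C)C(C)(C)C)C=C
F3 | step 12 | (E)-alkenyl phenyl sulfone from F2 (vinyl group converted to (E)-CH=CH–SO2Ph) | C=C(C)/C(CC/C(C)=C/CO[Si](c1ccccc1)(c1ccccc1)C(C)(C)C)=C(\C)CCC(=O)[C@](C)(CO[Si](C)(C)C(C)(C)C)/C=C/S(=O)(=O)c1ccccc1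
F4 | step 12 | 19-[(tert-butyldimethylsilyl)oxy]-15-[(tert-butyldiphenylsilyl)oxy]-6α-(phenylsulfonyl)labda-8,13E-dien-3-one (5α-H, 10β-CH3) | CC1=C(CC/C(C)=C/CO[Si](c5ccccc5)(c5ccccc5)C(C)(C)C)[C@@]2(C)CCC(=O)[C@](C)(CO[Si](C)(C)C(C)(C)C)[C@@H]2[C@@H](S(=O)(=O)c5ccccc5)C1
F5 | step 12 | 19-[(tert-butyldimethylsilyl)oxy]-15-[(tert-butyldiphenylsilyl)oxy]-6α-(phenylsulfonyl)labda-8,13E-dien-3α-ol | CC1=C(CC/C(C)=C/CO[Si](c5ccccc5)(c5ccccc5)C(C)(C)C)[C@@]2(C)CC[C@@H](O)[C@](C)(CO[Si](C)(C)C(C)(C)C)[C@@H]2[C@@H](S(=O)(=O)c5ccccc5)C1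
F6 | step 12 | 19-[(tert-butyldimethylsilyl)oxy]-15-[(tert-butyldiphenylsilyl)oxy]-3α-hydroxylabda-8,13E-dien-6-one (C19 TBS ether of 22) | CC1=C(CC/C(C)=C/CO[Si](c5ccccc5)(c5ccccc5)C(C)(C)C)[C@@]2(C)CC[C@@H](O)[C@](C)(CO[Si](C)(C)C(C)(C)C)[C@@H]2C(=O)C1
F7 | step 14 | 6α-(4,4,5,5-tetramethyl-1,3,2-dioxaborolan-2-yl) derivative of 20 (sultone sulfur remains β) | CC1=C(CC/C(C)=C/CO[Si](c5ccccc5)(c5ccccc5)C(C)(C)C)[C@@]2(C)CC[C@@H](O)[C@](C)(CO3)[C@@H]2[C@](B4OC(C)(C)C(C)(C)O4)(S3(=O)=O)C1
F8 | step 2 | (3E)-7-[(tert-butyldimethylsilyl)oxy]-3-iodo-4-methylhept-3-en-1-ol | OCC/C(I)=C(/C)CCCO[Si](C)(C)C(C)(C)C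
F9 | step 16 | 15-[(tert-butyldiphenylsilyl)oxy]-6-oxolabda-8,13E-diene-3α,19-diyl bis(3-methylbutanoate) | CC1=C(CC/C(C)=C/CO[Si](c5ccccc5)(c5ccccc5)C(C)(C)C)[C@@]2(C)CC[C@@H](OC(=O)CC(C)C)[C@](C)(COC(=O)CC(C)C)[C@@H]2C(=O)C1
A1 | alternative 1 | methyl (2E,6E,10E)-13-[(2S,3R)-3-(acetoxymethyl)-3-methyloxiran-2-yl]-3,7,11-trimethyltrideca-2,6,10-trienoate | COC(=O)/C=C(\C)CC/C=C(\C)CC/C=C(\C)CC[C@@H]1O[C@]1(C)COC(C)=O
A2 | alternative 1 | methyl 19-acetoxy-3β-hydroxylabda-8,13E-dien-15-oate (drawn as the Δ8 alkene isomer; no oxygen at C6) | CC1=C(CC/C(C)=C/C(=O)OC)[C@@]2(C)CC[C@H](O)[C@](C)(COC(C)=O)[C@@H]2CC1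
A3 | alternative 2 | (S)-Wieland–Miescher ketone, (8aS)-8a-methyl-3,4,8,8a-tetrahydronaphthalene-1,6(2H,7H)-dione | C[C@]12CCC(=O)C=C1CCCC2=O
A4 | alternative 2 | 3α,19-bis[(tert-butyldimethylsilyl)oxy]-8-methyl trans-decalin C9 enol triflate (Δ8; labdane C1–C10, C17–C20; no oxygen at C6) | CC1=C(OS(=O)(=O)C(F)(F)F)[C@@]2(C)CC[C@@H](O[Si](C)(C)C(C)(C)C)[C@](C)(CO[Si](C)(C)C(C)(C)C)[C@@H]2CC1
A5 | alternative 3 | ring-A diene: 1-ethenyl-2-methylcyclohexene carrying 5-[(tert-butyldimethylsilyl)oxy] and 6-methyl-6-{[(tert-butyldimethylsilyl)oxy]methyl} groups (labdane C3 R, C4 S) | C=CC1=C(C)CC[C@@H](O[Si](C)(C)C(C)(C)C)[C@]1(C)CO[Si](C)(C)C(C)(C)C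
A6 | alternative 3 | Diels–Alder adduct: 1,4-diene (Δ5 and Δ8) with C9 methyl ester, 10β-CH3, 3α- and 19-silyloxy groups | CC1=C(C(=O)OC)[C@@]2(C)CC[C@@H](O[Si](C)(C)C(C)(C)C)[C@](C)(CO[Si](C)(C)C(C)(C)C)C2=CC1
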